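**Assumption:** the acetal/lactol carbon of the oxolane ring is carried as a mixture of epimers (left undefined in the SMILES); this is harmless because that carbon becomes the sp2 CH of a terminal alkene in step 11. (R)-(+)-α-Terpineol and 5-chloro-2,4,6-trifluorobenzene-1,3-dicarbonitrile are taken as commercial.

**Plan** (benzopyran locants: O1, C2 quaternary ether carbon, C3 ring-fusion CH, C4 benzylic CH, C4a–C8a aryl)

1. Retrosynthesis: the two formyls go back to nitriles and the two phenols to methyl ethers; the ring C(CH3)=CH bond of the ten-membered ring is cut (metathesis); the aryl C4a–C4 bond is cut to an aryl radical and a Z-alkene; the aryl ether O1–C8a bond is cut (SNAr); the C3–CH2 bond and the C4 alkene go back to a 2,3-epoxy alcohol; its methyl ketone precursor is the ozonolysis product of (R)-α-terpineol.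
2. Forward order: open chain first, then the aryl ether, then the dihydropyran ring, then the ten-membered ring, then nitrile → formyl and O-demethylation.
3. Stereochemistry: the CH bearing the hydroxyisopropyl group comes from (R)-α-terpineol; C2 and C3 come from a Sharpless epoxidation followed by invertive epoxide opening; C4 is set in the radical ring closure; the Z ring alkene is set by the ring in the metathesis.
4. Enabling feature: C4a is ortho to the ether-bearing C8a, so a radical on C4a reaches an alkene carbon on C3 through O1–C2–C3 in a 6-exo mode. C4a is also the one ring carbon meta to both latent formyl carbons (C6, C8), so in the chlorotrifluoro-dinitrile it keeps its chloride through the SNAr steps, while the nitriles make the ring SNAr-active and reducible.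

Key step: step 9

**Step 1**
Reactants: 1 (R)-(+)-α-terpineol
Product: 3 keto acetal (methyl ketone with a 5-methoxy-2,2-dimethyloxolane ring; R at the oxolane C3), via keto lactol 2 (not isolated)
Conditions: O3, CH2Cl2/MeOH, −78 °C; Me2S, −78 °C → rt; then PPTS (cat.), MeOH, rt
Reagents that add atoms: ozone, [O-][O+]=O; methanol, CO
Why: Ozonolysis with reductive work-up cleaves the only alkene to a methyl ketone and an aldehyde; the tertiary hydroxyl closes onto the aldehyde as a five-membered lactol, which PPTS/MeOH should convert into the cyclic methyl acetal, masking aldehyde and tertiary alcohol together without touching the stereocentre.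

**Step 2**
Reactants: 3 keto acetal; 4 triethyl phosphonoacetate
Product: 5 E-enoate
Conditions: NaH, THF, 0 → 50 °C
Reagents that add atoms: 4 triethyl phosphonoacetate, CCOC(=O)CP(=O)(OCC)OCC
Why: Horner–Wadsworth–Emmons olefination of a methyl ketone should favour the E trisubstituted enoate (ester trans to the longer chain); the minor Z isomer is to be removed by chromatography here or after step 3.

**Step 3**
Reactants: 5 E-enoate
Product: 6 E-allylic alcohol
Conditions: DIBAL-H, CH2Cl2, −78 °C; aq. Rochelle salt
Reagents that add atoms: none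
Why: DIBAL 1,2-reduction of an α,β-unsaturated ester to the allylic alcohol; the acetal is inert to hydride.

**Step 4**
Reactants: 6 E-allylic alcohol
Product: 7 (2R,3R)-epoxy alcohol
Conditions: Ti(OiPr)4 (cat.), D-(−)-diethyl tartrate (cat.), t-BuOOH, 4 Å MS, CH2Cl2, −20 °C
Reagents that add atoms: tert-butyl hydroperoxide, CC(C)(C)OO
Why: Sharpless asymmetric epoxidation; with D-(−)-tartrate an E-3,3-disubstituted allylic alcohol should give the (2R,3R)-epoxide (mirror image of the geraniol/L-(+)-tartrate case), which fixes the future quaternary ether carbon by reagent control.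

**Step 5**
Reactants: 7 epoxy alcohol; 8 4-bromo-2-methylbut-1-ene
Product: 9 (2S,3R)-1,3-diol
Conditions: Mg, THF (Grignard from 8); CuI (cat.), THF, −40 → 0 °C; aq. work-up
Reagents that add atoms: 8 4-bromo-2-methylbut-1-ene, C=C(C)CCBr
Why: Copper-catalysed Grignard opening of a 3,3-disubstituted 2,3-epoxy alcohol should occur at C-2 (C-3 is fully substituted) with inversion, setting the ring-fusion CH relative to the tertiary carbinol and giving the 1,3-diol.

**Step 6**
Reactants: 9 1,3-diol
Product: 10 β-hydroxy aldehyde
Conditions: TEMPO (cat.), PhI(OAc)2, CH2Cl2, rt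
Reagents that add atoms: none
Why: Oxoammonium (TEMPO) oxidation takes the primary alcohol to the aldehyde, leaves the tertiary alcohol untouched and is non-basic, so the α-stereocentre should survive; the aldehyde is used without storage.

**Step 7**
Reactants: 10 β-hydroxy aldehyde; 11 (2-methylpropyl)triphenylphosphonium bromide
Product: 12 Z-alkenyl carbinol
Conditions: NaHMDS, THF, 0 °C (ylide); then 10, −78 → 0 °C
Reagents that add atoms: 11 (2-methylpropyl)triphenylphosphonium bromide, CC(C)C[P+](c1ccccc1)(c1ccccc1)c1ccccc1.[Br-]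
Why: Salt-free Wittig reaction of a non-stabilised ylide should give the Z-alkene; the ylide is too weak a base to deprotonate the tertiary alcohol, and addition at −78 °C should outrun enolisation.

**Step 8**
Reactants: 12 Z-alkenyl carbinol; 13 5-chloro-2,4,6-trifluorobenzene-1,3-dicarbonitrile
Product: 15 dimethoxy aryl ether (tertiary alkyl ether of 5-chloro-2,6-dimethoxy-1,3-dicyanobenzene at C4), via difluoro aryl ether 14 (not isolated)
Conditions: KHMDS, THF, −78 °C; 13, −78 → −20 °C; then NaOMe, MeOH, 0 °C → rt
Reagents that add atoms: 13 5-chloro-2,4,6-trifluorobenzene-1,3-dicarbonitrile, N#Cc1c(F)c(Cl)c(F)c(C#N)c1F; sodium methoxide, [Na+].[O-]C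
Why: SNAr of the potassium tertiary alkoxide on the polyfluoroarene should go first at C4 (equivalent to C6; para to one nitrile, ortho to the other), then methoxide replaces the two remaining activated fluorides; the chloride, meta to both nitriles, stays, and the O–C stereocentre is not involved.

**Step 9**
Reactants: 15 dimethoxy aryl ether
Product: 16 (2R,3S,4S)-chromane acetal
Conditions: 4DPAIPN (cat.), HCO2Na, cyclohexanethiol (cat.), DMSO, blue LEDs, rt
Reagents that add atoms: none
Why: The thiyl radical formed by photocatalytic oxidation abstracts hydrogen from formate to give CO2 radical anion, which reduces the dicyano-chloroarene; loss of chloride leaves a σ-radical at C4a that adds to the near carbon of the Z-alkene, and the resulting secondary alkyl radical takes hydrogen from the thiol, giving the isobutyl group directly. The closest known reaction type is the reductive aryl-radical cyclisation of o-halophenyl homoallyl ethers to 4-alkylchromanes (tin hydride or photoredox/formate). The dihydropyran ring closes 6-exo-trig; the 7-endo mode is disfavoured because that alkene carbon carries the isopropyl group. The new C4 stereocentre is controlled by C3: A1,3 strain of the Z-alkene holds the C3–H bond in the alkene plane, the O1–C2 tether delivers the aryl radical to the face on which C2 lies, and in the chair-like transition state the alkene terminus is pseudo-equatorial, so that the isobutyl group should end up trans to the C3 side chain (4S). The step needs ring closure to outrun hydrogen transfer to the aryl radical (thiol kept catalytic; 1,6-shift of the allylic C3–H is the main competitor) and needs the alkyl radical to be quenched before it reaches the 1,1-disubstituted alkene, which the thiol secures; the other alkene is out of reach of the aryl radical.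

**Step 10**
Reactants: 16 chromane acetal
Product: 17 chromane lactol
Conditions: AcOH/THF/H2O, 45 °C
Reagents that add atoms: water, O
Why: Mild acid hydrolysis of a 2-methoxyoxolane acetal to the lactol; the cyclic tertiary aryl ether and the 1,1-disubstituted alkene should tolerate aqueous acetic acid.

**Step 11**
Reactants: 17 chromane lactol; 18 methyltriphenylphosphonium bromide
Product: 19 diene with free tertiary alcohol
Conditions: KOtBu, THF, 0 °C → rt (excess ylide)
Reagents that add atoms: 18 methyltriphenylphosphonium bromide, C[P+](c1ccccc1)(c1ccccc1)c1ccccc1.[Br-]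
Why: Wittig methylenation of the lactol through its open hydroxy-aldehyde form gives the terminal alkene and releases the hydroxyisopropyl group; aryl nitriles are inert to the ylide.

**Step 12**
Reactants: 19 diene
Product: 20 macrocyclic dinitrile (Z ring alkene)
Conditions: Grubbs II (cat.), toluene (high dilution), 80 °C
Reagents that add atoms: none
Why: Ring-closing metathesis between the monosubstituted and the 1,1-disubstituted alkene; the two chains are trans-diequatorial on C2/C3 of the chromane and so held close, and the ring-cis (Z) trisubstituted alkene is the strongly preferred geometry in a ten-membered ring.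

**Step 13**
Reactants: 20 macrocyclic dinitrile
Product: 21 dialdehyde dimethyl ether
Conditions: DIBAL-H (excess), toluene, −78 → 0 °C; then 1 M HCl, THF, rt
Reagents that add atoms: water, O
Why: DIBAL adds once to each aryl nitrile to give aldimine-alanes that hydrolyse to the aldehydes on acidic work-up; the alkene and the tertiary alkoxide are inert.

**Step 14**
Reactants: 21 dialdehyde dimethyl ether
Product: 22 target CNP0570248.1
Conditions: NaSEt, DMF, 100 °C; then dil. HCl
Reagents that add atoms: none
Why: Thiolate SN2 O-demethylation of aryl methyl ethers that are ortho/para to formyl groups (vinylogous methyl esters); the tertiary ether and tertiary alcohol cannot react by SN2, so no stereocentre is at risk.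

**Compound list**

1 | (R)-(+)-α-terpineol; 2-[(1R)-4-methylcyclohex-3-en-1-yl]propan-2-ol | CC1=CC[C@@H](CC1)C(C)(C)O | starting material
2 | keto lactol; 4-[(3R)-5-hydroxy-2,2-dimethyloxolan-3-yl]butan-2-one | OC1C[C@H](C(C)(C)O1)CCC(C)=O | intermediate
3 | keto acetal; 4-[(3R)-5-methoxy-2,2-dimethyloxolan-3-yl]butan-2-one | COC1C[C@H](C(C)(C)O1)CCC(C)=O | intermediate
4 | triethyl phosphonoacetate | CCOC(=O)CP(=O)(OCC)OCC | starting material
5 | E-enoate; ethyl (2E)-5-[(3R)-5-methoxy-2,2-dimethyloxolan-3-yl]-3-methylpent-2-enoate | COC1C[C@H](C(C)(C)O1)CC/C(C)=C/C(=O)OCC | intermediate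
6 | E-allylic alcohol; (2E)-5-[(3R)-5-methoxy-2,2-dimethyloxolan-3-yl]-3-methylpent-2-en-1-ol | COC1C[C@H](C(C)(C)O1)CC/C(C)=C/CO | intermediate
7 | epoxy alcohol; [(2R,3R)-3-{2-[(3R)-5-methoxy-2,2-dimethyloxolan-3-yl]ethyl}-3-methyloxiran-2-yl]methanol | COC1C[C@H](C(C)(C)O1)CC[C@@]2(C)O[C@@H]2CO | intermediate
8 | 4-bromo-2-methylbut-1-ene | C=C(C)CCBr | starting material
9 | 1,3-diol; (2S,3R)-5-[(3R)-5-methoxy-2,2-dimethyloxolan-3-yl]-3-methyl-2-(3-methylbut-3-en-1-yl)pentane-1,3-diol | COC1C[C@H](C(C)(C)O1)CC[C@@](C)(O)[C@H](CO)CCC(C)=C | intermediate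
10 | β-hydroxy aldehyde; (2R,3R)-3-hydroxy-5-[(3R)-5-methoxy-2,2-dimethyloxolan-3-yl]-3-methyl-2-(3-methylbut-3-en-1-yl)pentanal | COC1C[C@H](C(C)(C)O1)CC[C@@](C)(O)[C@H](C=O)CCC(C)=C | intermediate
11 | (2-methylpropyl)triphenylphosphonium bromide | CC(C)C[P+](c1ccccc1)(c1ccccc1)c1ccccc1.[Br-] | starting material
12 | Z-alkenyl carbinol; (3R,4S,5Z)-1-[(3R)-5-methoxy-2,2-dimethyloxolan-3-yl]-3,7-dimethyl-4-(3-methylbut-3-en-1-yl)oct-5-en-3-ol | COC1C[C@H](C(C)(C)O1)CC[C@@](C)(O)[C@H](/C=C\C(C)C)CCC(C)=C | intermediate
13 | 5-chloro-2,4,6-trifluorobenzene-1,3-dicarbonitrile | N#Cc1c(F)c(Cl)c(F)c(C#N)c1F | starting material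
14 | difluoro aryl ether; 5-chloro-2,6-difluoro-4-{[(3R,4S,5Z)-1-[(3R)-5-methoxy-2,2-dimethyloxolan-3-yl]-3,7-dimethyl-4-(3-methylbut-3-en-1-yl)oct-5-en-3-yl]oxy}benzene-1,3-dicarbonitrile | COC1C[C@H](C(C)(C)O1)CC[C@@](C)(Oc2c(C#N)c(F)c(C#N)c(F)c2Cl)[C@H](/C=C\C(C)C)CCC(C)=C | intermediate
15 | dimethoxy aryl ether; 5-chloro-2,6-dimethoxy-4-{[(3R,4S,5Z)-1-[(3R)-5-methoxy-2,2-dimethyloxolan-3-yl]-3,7-dimethyl-4-(3-methylbut-3-en-1-yl)oct-5-en-3-yl]oxy}benzene-1,3-dicarbonitrile | COC1C[C@H](C(C)(C)O1)CC[C@@](C)(Oc2c(C#N)c(OC)c(C#N)c(OC)c2Cl)[C@H](/C=C\C(C)C)CCC(C)=C | intermediate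
16 | chromane acetal; (2R,3S,4S)-5,7-dimethoxy-2-{2-[(3R)-5-methoxy-2,2-dimethyloxolan-3-yl]ethyl}-2-methyl-3-(3-methylbut-3-en-1-yl)-4-(2-methylpropyl)-3,4-dihydro-2H-1-benzopyran-6,8-dicarbonitrile | COC1C[C@H](C(C)(C)O1)CC[C@@]2(C)Oc3c(C#N)c(OC)c(C#N)c(OC)c3[C@@H](CC(C)C)[C@@H]2CCC(C)=C | intermediate
17 | chromane lactol; (2R,3S,4S)-2-{2-[(3R)-5-hydroxy-2,2-dimethyloxolan-3-yl]ethyl}-5,7-dimethoxy-2-methyl-3-(3-methylbut-3-en-1-yl)-4-(2-methylpropyl)-3,4-dihydro-2H-1-benzopyran-6,8-dicarbonitrile | OC1C[C@H](C(C)(C)O1)CC[C@@]2(C)Oc3c(C#N)c(OC)c(C#N)c(OC)c3[C@@H](CC(C)C)[C@@H]2CCC(C)=C | intermediate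
18 | methyltriphenylphosphonium bromide | C[P+](c1ccccc1)(c1ccccc1)c1ccccc1.[Br-] | starting material
19 | diene; (2R,3S,4S)-2-[(3R)-3-(2-hydroxypropan-2-yl)hex-5-en-1-yl]-5,7-dimethoxy-2-methyl-3-(3-methylbut-3-en-1-yl)-4-(2-methylpropyl)-3,4-dihydro-2H-1-benzopyran-6,8-dicarbonitrile | C=CC[C@H](C(C)(C)O)CC[C@@]2(C)Oc3c(C#N)c(OC)c(C#N)c(OC)c3[C@@H](CC(C)C)[C@@H]2CCC(C)=C | intermediate
20 | macrocyclic dinitrile; the target skeleton with C≡N in place of each CHO and OCH3 in place of each phenolic OH, Z ring alkene, configurations as in the target | C/C1=C/C[C@H](C(C)(C)O)CC[C@@]2(C)Oc3c(C#N)c(OC)c(C#N)c(OC)c3[C@@H](CC(C)C)[C@@H]2CC1 | intermediate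
21 | dialdehyde dimethyl ether; the target with both phenols as methyl ethers | C/C1=C/C[C@H](C(C)(C)O)CC[C@@]2(C)Oc3c(C=O)c(OC)c(C=O)c(OC)c3[C@@H](CC(C)C)[C@@H]2CC1 | intermediate
22 | CNP0570248.1 | C/C1=C/C[C@H](C(C)(C)O)CC[C@@]2(C)Oc3c(C=O)c(O)c(C=O)c(O)c3[C@@H](CC(C)C)[C@@H]2CC1 | target

**Step count and risks**

Total steps: 14. Longest linear sequence: 14 (from 1).

Steps most likely to fail:

Step 12. Oligomerisation or double-bond migration may outrun closure of the medium ring, or the trisubstituted alkene may not form at a useful rate. The fallback closes the ring by reductive carbonyl coupling instead. It sets out from chromane lactol 17: ozonolysis of its only alkene (O3, CH2Cl2, −78 °C; Me2S) should give the methyl ketone keto lactol F1, and McMurry coupling of this ketone with the lactol aldehyde (TiCl3/Zn–Cu, DME, reflux, slow addition) should give the ring alkene directly, returning to the route at macrocyclic dinitrile 20. The ring-cis isomer is again the expected one, and the nitriles are the groups to watch under low-valent titanium.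

Step 9. Electron transfer to the trialkoxy-substituted ring may be too slow to cleave the chloride, or hydrogen transfer to the aryl radical may outrun ring closure. The fallback closes the ring one stage earlier on a more electron-poor arene. It sets out from 12 and 13: step 8 is stopped before methoxide is added and difluoro aryl ether 14 is isolated. This ring is reduced more easily and gives a more electrophilic aryl radical, so a milder photoreductant or tributyltin hydride/AIBN should suffice to reach difluoro chromane F2. Sodium methoxide in methanol then replaces both fluorides and the route is rejoined at chromane acetal 16.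

Step 7. The basic ylide may cause retro-aldol cleavage of the β-hydroxy aldehyde or epimerisation of its α-stereocentre. The fallback makes the alkene without base. It sets out from 10: Takai–Utimoto alkylidenation (1,1-diiodo-2-methylpropane, CrCl2, THF/DMF, rt) should give E-alkenyl carbinol F3. SNAr and methoxide exchange as in step 8 then lead through E difluoro aryl ether F4 (not isolated) to E dimethoxy aryl ether F5. Radical ring closure as in step 9 returns to the route at chromane acetal 16, because the alkene geometry disappears in that step; a weaker facial bias is expected for the E isomer.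

**Further compounds**

F1 | step 12 | keto lactol; (2R,3S,4S)-2-{2-[(3R)-5-hydroxy-2,2-dimethyloxolan-3-yl]ethyl}-5,7-dimethoxy-2-methyl-4-(2-methylpropyl)-3-(3-oxobutyl)-3,4-dihydro-2H-1-benzopyran-6,8-dicarbonitrile | OC1C[C@H](C(C)(C)O1)CC[C@@]2(C)Oc3c(C#N)c(OC)c(C#N)c(OC)c3[C@@H](CC(C)C)[C@@H]2CCC(C)=O
F2 | step 9 | difluoro chromane; (2R,3S,4S)-5,7-difluoro-2-{2-[(3R)-5-methoxy-2,2-dimethyloxolan-3-yl]ethyl}-2-methyl-3-(3-methylbut-3-en-1-yl)-4-(2-methylpropyl)-3,4-dihydro-2H-1-benzopyran-6,8-dicarbonitrile | COC1C[C@H](C(C)(C)O1)CC[C@@]2(C)Oc3c(C#N)c(F)c(C#N)c(F)c3[C@@H](CC(C)C)[C@@H]2CCC(C)=C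
F3 | step 7 | E-alkenyl carbinol; (3R,4S,5E)-1-[(3R)-5-methoxy-2,2-dimethyloxolan-3-yl]-3,7-dimethyl-4-(3-methylbut-3-en-1-yl)oct-5-en-3-ol | COC1C[C@H](C(C)(C)O1)CC[C@@](C)(O)[C@H](/C=C/C(C)C)CCC(C)=C
F4 | step 7 | E difluoro aryl ether; 5E isomer of 14 | COC1C[C@H](C(C)(C)O1)CC[C@@](C)(Oc2c(C#N)c(F)c(C#N)c(F)c2Cl)[C@H](/C=C/C(C)C)CCC(C)=C
F5 | step 7 | E dimethoxy aryl ether; 5E isomer of 15 | COC1C[C@H](C(C)(C)O1)CC[C@@](C)(Oc2c(C#N)c(OC)c(C#N)c(OC)c2Cl)[C@H](/C=C/C(C)C)CCC(C)=C
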